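Count the ligand first.

| flask | starting complex | incoming ligand | temperature | remark | time |
|---|---|---|---|---|---|
| Monday's | 0.24 M | 0.36 M | 110 °C | run made earlier |  |
| Friday's | 0.24 M | 0.54 M | 110 °C | run made earlier |  |
| amber | 0.24 M | 0.360 M | 110 °C | everything together at the start | 2.5 d |
| teal | 0.24 M | 0.360 M |  | everything together at the start at 90 °C, warmed to 110 °C at 40 h | 2.5 d |
| blue | 0.24 M (fed, over 40 h) | 0.360 M |  | the addition at 90 °C, then warmed to 110 °C; the feed brings no volume worth counting | 2.5 d |
| red | 0.24 M (fed, over 40 h) | 0.360 M | 110 °C | all else is in the flask from the start; the feed brings no volume worth counting | 2.5 d |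

Monday's run (percent of the starting complex charged)

| time / d | complex with two exchanged / % | complex with one exchanged / % |
|---|---|---|
| 0.125 | 5.6 | 14.5 |
| 0.417 | 26.0 | 17.7 |
| 0.625 | 34.2 | 15.3 |
| 1.04 | 46.1 | 12.2 |
| 1.67 | 54.2 | 9.6 |
| 2.08 | 56.7 | 6.3 |
| 2.50 | 58.8 | 5.7 |

Friday's run (percent of the starting complex charged)

| time / h | complex with two exchanged / % | complex with one exchanged / % |
|---|---|---|
| 0.500 | 0.3 | 5.6 |
| 0.667 | 0.6 | 6.5 |
| 1.00 | 2.6 | 9.7 |
| 1.50 | 3.8 | 12.7 |
| 2.50 | 8.0 | 16.1 |
| 4.00 | 16.2 | 17.6 |
| 6.00 | 24.9 | 18.7 |

(readings scatter by 0.5 percentage points)

- the earlier runs do not show what temperature does; that part of a forecast is a guess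

1. the flask that comes out highest in amount of complex with two exchanged, in percent of the starting complex charged, or "all alike" when all lie within 1.5 percentage points (amber / teal / blue / red / all alike)
2. complex with two exchanged at the end, in percent of the starting complex charged, amber
3. complex with two exchanged at the end, in percent of the starting complex charged, teal
4. complex with two exchanged at the end, in percent of the starting complex charged, blue
5. complex with two exchanged at the end, in percent of the starting complex charged, red

Each complex with two exchanged holds two incoming ligands. Our ligand ceiling is therefore the incoming ligand charged divided by twice the starting complex charged, here 75.0%. With 0.24 M of starting complex charged, control changes hands at 0.480 M of incoming ligand: below that crossing incoming ligand is the limiting reagent, above it starting complex is. Amber, teal, blue and red each carry 0.360 M, under the crossing, so incoming ligand is their limiting reagent.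

Take ligand first, though the recipes hold it. Friday's run, past the crossing at 0.54 M, read 24.9% at 6.00 h, while Monday's run needed 0.417 d for 26.0%. So of these two runs, the one with more incoming ligand climbed faster.

Then time. Monday's run gained 2.1 percentage points over its last 10.1 h and read 58.8%, so we expect amber, its repeat, to end near that.

Then the cold hold. Teal has 20.0 h at 110 °C, a third of its time. Monday's run read 46.1% at 1.04 d, and we guess teal ends somewhat above that, taking its 40 h at 90 °C as worth more than the 4.96 h at 110 °C that separate the two times.

Then the feed. Red keeps 2.5 d at 110 °C, longer than teal's warm time, so we place it between amber and teal. Blue has teal's warm time with its complex arriving late, so we place it lowest.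

The forecast, which says of red that “feeding only delays the reaction”, gives amber 59%, teal 49%, blue 45% and red 52%, with amber highest.

The flasks give amber 58.5%, teal 48.3%, blue 45.3% and red 53.2%, and amber is highest.

    starting complex + incoming ligand → leaving ligand + complex with one exchanged (k = 0.220 L mol⁻¹ h⁻¹, Ea = 96.0 kJ mol⁻¹)
    complex with one exchanged + incoming ligand → leaving ligand + complex with two exchanged (k = 0.680 L mol⁻¹ h⁻¹, Ea = 100 kJ mol⁻¹)
    leaving ligand + complex with one exchanged → side product (k = 0.0880 L mol⁻¹ h⁻¹, Ea = 99.0 kJ mol⁻¹)
    (constants at 110 °C)

Amber ends 17 points under its ceiling, with 9.7% of its incoming ligand left. Blue's neighbour, with 0.90 M of incoming ligand, stands past the crossing, at 3.75 equiv, so starting complex is its limiting reagent. That flask ends at 88.1%, with 51.2% of its incoming ligand and 5.2% of the starting complex left.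

All runs are simulated with constants of no real substance; noise was put on by code.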